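**Plan**

- Retrosynthetically the C3=C4 enol is returned to a saturated lactone with a C3 methylene, the lactone acyl bond O1–C2 is opened, and the C5–C4 bond is cut to give an aryl-lactic acid enolate (C5) and methyl cinnamate (C4, C3, C2).
- This is possible because the quaternary ring carbon C5 holds the lactone oxygen O1, the ester carbon and a CH2 bound to C6 of the chroman (para to the chroman oxygen), which is the oxygenated carbon framework of tyrosine; its fourth neighbour C4 ends as an sp2 carbon of the enol and needs no control.
- In the forward direction the chroman ring is built first on the tyrosine-derived phenol; a temporary cis-2-tert-butyl-1,3-dioxolan-4-one ring is then made and its enolate forms C5–C4; the lactone ring closes last, when methoxide opens the dioxolanone and the freed C5 alkoxide acylates on the cinnamate ester.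
- C3 is finally hydroxylated and oxidised, and the 2,3-dioxo lactone enolises to the target.
- The single stereocentre C5 (R) descends from the α-carbon of L-tyrosine: diazotisation goes with retention, the acetal carbon stores the chirality while C5 is trigonal, and the cinnamate enters anti to tert-butyl.

Key step: step 6

Remark: the lactone is numbered O1, C2 (carbonyl), C3, C4 (phenyl-bearing), C5 (quaternary) and "chroman" means 3,4-dihydro-2H-chromene; the PhCH centre and the later C3 carbinol centre are carried as mixtures because both end as sp2 carbons, and racemic trans-3-phenyl-2-(phenylsulfonyl)oxaziridine is assumed in step 8.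

**Route**

Step 1
Reactants: 1 L-tyrosine
Product: 3 (2S)-2-hydroxy-3-(4-hydroxyphenyl)propanoic acid, via α-lactone 2 (not isolated)
Conditions: NaNO2 (2 equiv), 1 M aqueous H2SO4, 0 °C to rt
Reagents that add atoms: water, O
Why: Diazotisation of the α-amino acid gives a diazonium ion that the neighbouring carboxylate displaces with inversion to α-lactone 2, which water opens at the α-carbon with a second inversion, so that hydroxyl replaces the amino group with net retention of the (S) configuration and no new stereocentre is created.

Step 2
Reactants: 3 (2S)-2-hydroxy-3-(4-hydroxyphenyl)propanoic acid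
Product: 4 methyl (2S)-2-hydroxy-3-(4-hydroxyphenyl)propanoate
Conditions: MeOH, H2SO4 (cat.), reflux
Reagents that add atoms: methanol, CO
Why: Fischer esterification in excess methanol masks the carboxylic acid, which would otherwise compete as a nucleophile for the allyl cation of the next step, and keeps the substrate soluble in a chlorinated solvent, while the stereocentre is not involved.

Step 3
Reactants: 4 methyl (2S)-2-hydroxy-3-(4-hydroxyphenyl)propanoate; 5 2-methylbut-3-en-2-ol
Product: 7 methyl (2S)-3-(2,2-dimethylchroman-6-yl)-2-hydroxypropanoate, via o-prenylphenol 6 (not isolated)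
Conditions: 5 (1.3 equiv, slow addition), Amberlyst 15 (sulfonic acid resin), 1,2-dichloroethane, 70 °C
Reagents that add atoms: none
Why: Acid-catalysed Friedel–Crafts allylation of the phenol by the dimethylallyl cation from tertiary allylic alcohol 5 can only occur ortho to the hydroxyl because the para position is blocked, giving 6, whose trisubstituted alkene is then protonated and captured by the phenol oxygen in a Markovnikov 6-endo hydroalkoxylation that closes the 2,2-dimethylchroman ring, the manifold used in tocopherol-type chroman syntheses from phenols and tertiary allylic alcohols, with the α-hydroxy ester stereocentre as a spectator.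

Step 4
Reactants: 7 methyl (2S)-3-(2,2-dimethylchroman-6-yl)-2-hydroxypropanoate
Product: 8 (2S)-3-(2,2-dimethylchroman-6-yl)-2-hydroxypropanoic acid
Conditions: LiOH·H2O (2.5 equiv), THF/H2O, 0 °C to rt; then 1 M HCl
Reagents that add atoms: lithium hydroxide, [Li+].[OH-]
Why: Saponification of the methyl ester by acyl–oxygen cleavage at low temperature frees the acid needed for acetalisation, the α-carbon of an α-hydroxy ester being too weakly acidic to epimerise under these conditions and the chroman ether being inert to base.

Step 5
Reactants: 8 (2S)-3-(2,2-dimethylchroman-6-yl)-2-hydroxypropanoic acid; 9 pivalaldehyde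
Product: 10 (2S,5S)-cis-2-tert-butyl-5-[(2,2-dimethylchroman-6-yl)methyl]-1,3-dioxolan-4-one
Conditions: 9 (2 equiv), p-TsOH·H2O (cat.), H2SO4 (trace), pentane, reflux, Dean–Stark trap; cis isomer purified by crystallisation or chromatography
Reagents that add atoms: none
Why: Acid-catalysed acetalisation of the α-hydroxy acid with pivalaldehyde under azeotropic removal of water gives the 2-tert-butyl-1,3-dioxolan-4-one, in which the new acetal centre C2 is set by the existing C5 centre because the isomer with tert-butyl and arylmethyl cis on the five-membered ring is favoured, and the cis isomer is purified because the trans isomer would carry the opposite sense of induction into step 6.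

Step 6
Reactants: 10 (2S,5S)-cis-2-tert-butyl-5-[(2,2-dimethylchroman-6-yl)methyl]-1,3-dioxolan-4-one; 11 methyl (E)-cinnamate
Product: 14 (2S,5R)-2-tert-butyl-5-[(2,2-dimethylchroman-6-yl)methyl]-5-(3-methoxy-3-oxo-1-phenylpropyl)-1,3-dioxolan-4-one (both epimers at the PhCH carbon), via lithium dioxolanone enolate 12 (not isolated), via lithium ester enolate 13 (not isolated)
Conditions: LiN(iPr)2 (1.1 equiv), THF/DMPU, −78 °C; then 11 (1.3 equiv), −78 to −50 °C; AcOH, −78 °C
Reagents that add atoms: none
Why: LiN(iPr)2 removes the C5 proton of 10 to give planar lithium enolate 12, whose nucleophilic carbon adds to the β-carbon of 11 to form the C5–C4 bond and ester enolate 13, which is protonated by the cold acetic acid quench. The closest known reaction type is the Michael addition of lithium enolates of cis-2-tert-butyl-1,3-dioxolan-4-ones to nitroalkenes, enones and enoates within the self-regeneration-of-stereocentres concept, together with the 1,4-addition of lithium ester enolates to cinnamates at −78 °C. No ring is closed in this step; the lactone ring is closed in step 7. The new quaternary centre C5 is controlled by the acetal carbon C2, whose tert-butyl group shields one face of the enolate so that the cinnamate bonds on the face the hydrogen occupied, which gives (5R) with overall retention of the tyrosine configuration, whereas the PhCH centre is left uncontrolled because it becomes the sp2 carbon C4 of the target. The step needs 1,4- rather than 1,2-addition and addition that outruns decay of the enolate: the fully substituted, hindered enolate carbon and the β-aryl enoate disfavour attack at the ester carbonyl, DMPU favours the conjugate pathway, and holding the mixture at or below −50 °C suppresses fragmentation of 12 and retro-Michael reaction of 13.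

Step 7
Reactants: 14 (2S,5R)-2-tert-butyl-5-[(2,2-dimethylchroman-6-yl)methyl]-5-(3-methoxy-3-oxo-1-phenylpropyl)-1,3-dioxolan-4-one
Product: 16 methyl (2R)-2-[(2,2-dimethylchroman-6-yl)methyl]-5-oxo-3-phenyloxolane-2-carboxylate (both epimers at the PhCH carbon), via sodium tertiary alkoxide 15 (not isolated)
Conditions: NaOMe (0.3 equiv), MeOH, 0 °C to rt; AcOH
Reagents that add atoms: methanol (delivered as methoxide), CO
Why: Methoxide attacks the activated acyl-acetal carbonyl of the dioxolanone in a transesterification, the hemiacetal alkoxide expels pivalaldehyde, and tertiary alkoxide 15 closes the γ-lactone by 5-exo-trig acyl substitution on the side-chain ester placed 1,4 to it with regeneration of methoxide, C5 being quaternary and unable to epimerise and any ester exchange being degenerate because the base matches the methyl esters.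

Step 8
Reactants: 16 methyl (2R)-2-[(2,2-dimethylchroman-6-yl)methyl]-5-oxo-3-phenyloxolane-2-carboxylate
Product: 18 methyl (2R)-2-[(2,2-dimethylchroman-6-yl)methyl]-4-hydroxy-5-oxo-3-phenyloxolane-2-carboxylate (mixture at the CHOH and PhCH carbons), via sodium lactone enolate 17 (not isolated)
Conditions: NaN(SiMe3)2 (1.2 equiv), THF, −78 °C; then 3-phenyl-2-(phenylsulfonyl)oxaziridine (1.5 equiv), −78 °C; AcOH, −78 °C
Reagents that add atoms: 3-phenyl-2-(phenylsulfonyl)oxaziridine, O=S(=O)(c1ccccc1)N1OC1c1ccccc1
Why: In this Davis oxidation NaN(SiMe3)2 forms sodium enolate 17 at C3, the only enolisable position because C5 is quaternary, and the enolate carbon attacks the electrophilic oxygen of the N-sulfonyloxaziridine to give the α-hydroxy lactone after collapse of the hemiaminal, the new C3 carbinol centre being formed without any need for control since it is erased in step 9.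

Step 9
Reactants: 18 methyl (2R)-2-[(2,2-dimethylchroman-6-yl)methyl]-4-hydroxy-5-oxo-3-phenyloxolane-2-carboxylate
Product: 20 4'-dehydroxy aspernolide A [methyl (2R)-2-[(2,2-dimethylchroman-6-yl)methyl]-4-hydroxy-5-oxo-3-phenyl-2,5-dihydrofuran-2-carboxylate], via 2,3-dioxo lactone 19 (not isolated)
Conditions: Dess–Martin periodinane (1.2 equiv), CH2Cl2, 0 °C to rt
Reagents that add atoms: none
Why: Dess–Martin oxidation of the secondary alcohol gives 2,3-dioxo lactone 19, whose acidic benzylic C4–H allows tautomerisation to the C3=C4 enol conjugated with both the phenyl ring and the lactone carbonyl, so that the two transient stereocentres vanish and only the quaternary C5 (R) centre, untouched by the oxidant, remains.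

**Compound list**

1 | L-tyrosine | N[C@@H](Cc1ccc(O)cc1)C(=O)O | starting material
2 | (3R)-3-(4-hydroxybenzyl)oxiran-2-one (α-lactone) | O1[C@H](Cc2ccc(O)cc2)C1=O | intermediate (not isolated)
3 | (2S)-2-hydroxy-3-(4-hydroxyphenyl)propanoic acid | O[C@@H](Cc1ccc(O)cc1)C(=O)O | intermediate
4 | methyl (2S)-2-hydroxy-3-(4-hydroxyphenyl)propanoate | O[C@@H](Cc1ccc(O)cc1)C(=O)OC | intermediate
5 | 2-methylbut-3-en-2-ol | CC(C)(O)C=C | starting material
6 | methyl (2S)-2-hydroxy-3-[4-hydroxy-3-(3-methylbut-2-en-1-yl)phenyl]propanoate | O[C@@H](Cc1ccc(O)c(CC=C(C)C)c1)C(=O)OC | intermediate (not isolated)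
7 | methyl (2S)-3-(2,2-dimethylchroman-6-yl)-2-hydroxypropanoate | O[C@@H](Cc1ccc2c(c1)CCC(C)(C)O2)C(=O)OC | intermediate
8 | (2S)-3-(2,2-dimethylchroman-6-yl)-2-hydroxypropanoic acid | O[C@@H](Cc1ccc2c(c1)CCC(C)(C)O2)C(=O)O | intermediate
9 | pivalaldehyde | CC(C)(C)C=O | starting material
10 | (2S,5S)-cis-2-tert-butyl-5-[(2,2-dimethylchroman-6-yl)methyl]-1,3-dioxolan-4-one | CC(C)(C)[C@H]1O[C@@H](Cc2ccc3c(c2)CCC(C)(C)O3)C(=O)O1 | intermediate
11 | methyl (E)-cinnamate | COC(=O)/C=C/c1ccccc1 | starting material
12 | lithium (2S)-2-tert-butyl-5-[(2,2-dimethylchroman-6-yl)methyl]-1,3-dioxol-4-olate | CC(C)(C)[C@H]1OC(Cc2ccc3c(c2)CCC(C)(C)O3)=C([O-])O1.[Li+] | intermediate (not isolated)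
13 | lithium ester enolate of 14 | CC(C)(C)[C@H]1O[C@](Cc2ccc3c(c2)CCC(C)(C)O3)(C(C=C([O-])OC)c2ccccc2)C(=O)O1.[Li+] | intermediate (not isolated)
14 | (2S,5R)-2-tert-butyl-5-[(2,2-dimethylchroman-6-yl)methyl]-5-(3-methoxy-3-oxo-1-phenylpropyl)-1,3-dioxolan-4-one, both epimers at the PhCH carbon | CC(C)(C)[C@H]1O[C@](Cc2ccc3c(c2)CCC(C)(C)O3)(C(CC(=O)OC)c2ccccc2)C(=O)O1 | intermediate
15 | sodium alkoxide of dimethyl (2R)-2-[(2,2-dimethylchroman-6-yl)methyl]-2-hydroxy-3-phenylpentanedioate | COC(=O)[C@@]([O-])(Cc1ccc2c(c1)CCC(C)(C)O2)C(CC(=O)OC)c1ccccc1.[Na+] | intermediate (not isolated)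
16 | methyl (2R)-2-[(2,2-dimethylchroman-6-yl)methyl]-5-oxo-3-phenyloxolane-2-carboxylate, both epimers at the PhCH carbon | COC(=O)[C@]1(Cc2ccc3c(c2)CCC(C)(C)O3)OC(=O)CC1c1ccccc1 | intermediate
17 | sodium enolate of 16 | COC(=O)[C@]1(Cc2ccc3c(c2)CCC(C)(C)O3)OC([O-])=CC1c1ccccc1.[Na+] | intermediate (not isolated)
18 | methyl (2R)-2-[(2,2-dimethylchroman-6-yl)methyl]-4-hydroxy-5-oxo-3-phenyloxolane-2-carboxylate, mixture at the CHOH and PhCH carbons | COC(=O)[C@]1(Cc2ccc3c(c2)CCC(C)(C)O3)OC(=O)C(O)C1c1ccccc1 | intermediate
19 | methyl (2R)-2-[(2,2-dimethylchroman-6-yl)methyl]-4,5-dioxo-3-phenyloxolane-2-carboxylate | COC(=O)[C@]1(Cc2ccc3c(c2)CCC(C)(C)O3)OC(=O)C(=O)C1c1ccccc1 | intermediate (not isolated)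
20 | 4'-dehydroxy aspernolide A, methyl (2R)-2-[(2,2-dimethylchroman-6-yl)methyl]-4-hydroxy-5-oxo-3-phenyl-2,5-dihydrofuran-2-carboxylate | COC(=O)[C@]1(Cc2ccc3c(c2)CCC(C)(C)O3)OC(=O)C(O)=C1c1ccccc1 | target

**Count and risks**

Total step count: 9. Longest linear sequence: 9 steps (1 to 20).

Steps most likely to fail:

Step 6. The addition of the hindered enolate to the only moderately electrophilic enoate may be slower than fragmentation of the enolate, and attack at the ester carbonyl or oligomerisation of the cinnamate may compete. The fallback sets out from 10: the same lithium enolate is added at −78 °C to commercial 5-benzylidene-2,2-dimethyl-1,3-dioxane-4,6-dione, a doubly activated acceptor that can only react 1,4 and gives a stabilised anion. This should give the adduct (2S,5R)-2-tert-butyl-5-[(2,2-dimethylchroman-6-yl)methyl]-5-[(2,2-dimethyl-4,6-dioxo-1,3-dioxan-5-yl)(phenyl)methyl]-1,3-dioxolan-4-one F1. Heating in methanol–pyridine opens the dioxanedione with loss of acetone to the malonic acid monomethyl ester F2, which decarboxylates on continued heating and so comes back to the route at 14.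

Step 8. The lactone enolate may undergo ring-opening retro-Michael fragmentation, or add to the sulfonimine formed from the oxidant, instead of accepting oxygen cleanly. The fallback sets out from 16: condensation at C3 with tert-butoxybis(dimethylamino)methane (Bredereck's reagent, toluene, 90 °C) needs no strong base and gives the 3-(dimethylaminomethylidene) lactone F3. Cleavage of its enamine double bond with singlet oxygen (O2, hν, tetraphenylporphyrin, CH2Cl2, −78 °C) through the dioxetane releases N,N-dimethylformamide and delivers 19, which enolises. The route is thus rejoined at 20, without 18 and without the oxidant of step 9.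

Step 3. Double allylation of the arene, O-alkylation of the secondary alcohol and self-condensation of the allylic alcohol may leave little of the chroman. The fallback sets out from 4: the phenol is O-alkylated with 3-chloro-3-methylbut-1-yne (DBU, CuCl2 cat., MeCN, 0 °C) to methyl (2S)-2-hydroxy-3-{4-[(2-methylbut-3-yn-2-yl)oxy]phenyl}propanoate F4. On heating (xylene, 140 °C) this should undergo aryl propargyl Claisen rearrangement, hydrogen shift and 6π-electrocyclisation to methyl (2S)-3-(2,2-dimethyl-2H-chromen-6-yl)-2-hydroxypropanoate F5. Hydrogenation of the chromene double bond (H2, Pd/C, EtOAc) returns to the route at 7.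

**Further compounds**

F1 | step 6 | (2S,5R)-2-tert-butyl-5-[(2,2-dimethylchroman-6-yl)methyl]-5-[(2,2-dimethyl-4,6-dioxo-1,3-dioxan-5-yl)(phenyl)methyl]-1,3-dioxolan-4-one | CC(C)(C)[C@H]1O[C@](Cc2ccc3c(c2)CCC(C)(C)O3)(C(C2C(=O)OC(C)(C)OC2=O)c2ccccc2)C(=O)O1
F2 | step 6 | 2-{[(2S,4R)-2-tert-butyl-4-[(2,2-dimethylchroman-6-yl)methyl]-5-oxo-1,3-dioxolan-4-yl](phenyl)methyl}-3-methoxy-3-oxopropanoic acid | CC(C)(C)[C@H]1O[C@](Cc2ccc3c(c2)CCC(C)(C)O3)(C(C(C(=O)O)C(=O)OC)c2ccccc2)C(=O)O1
F3 | step 8 | methyl (2R)-4-(dimethylaminomethylidene)-2-[(2,2-dimethylchroman-6-yl)methyl]-5-oxo-3-phenyloxolane-2-carboxylate | COC(=O)[C@]1(Cc2ccc3c(c2)CCC(C)(C)O3)OC(=O)C(=CN(C)C)C1c1ccccc1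
F4 | step 3 | methyl (2S)-2-hydroxy-3-{4-[(2-methylbut-3-yn-2-yl)oxy]phenyl}propanoate | O[C@@H](Cc1ccc(OC(C)(C)C#C)cc1)C(=O)OC
F5 | step 3 | methyl (2S)-3-(2,2-dimethyl-2H-chromen-6-yl)-2-hydroxypropanoate | O[C@@H](Cc1ccc2c(c1)C=CC(C)(C)O2)C(=O)OC
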